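**Strategy.** The oxane ring (O, C4, C3, C2, C1, C15; cembrane numbering) is cut into two three-atom units, C2–C3–C4 and C1–C15–O. Its trans C3–O/C4–O array on a fully substituted C4 next to the C2 methylene is read as an epoxygeraniol unit. The dianion of a β-hydroxy ester is alkylated by the C2–I carbon of a (2S,3R)-epoxy iodide and, in the same operation, its tertiary oxygen opens the epoxide at C4 with inversion. The ester at C1 is later exchanged for C14 by radical decarboxylative coupling (sets C1). The 14-membered ring is closed at C7–C8 by Nozaki–Hiyama–Kishi reaction, and C7 is set by Corey–Bakshi–Shibata reduction.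

Key step: step 3

Remark: cembrane numbering is used throughout (C1 = ring CH bonded to C15Me2); compounds 1, 4, 10 and 11 are taken as commercial.

Step 1
Reactants: 1 geraniol
Product: 2 (2R,3R)-2,3-epoxygeraniol
Conditions: Ti(OiPr)4 (cat.), D-(−)-diethyl tartrate (cat.), t-BuOOH, 4 Å MS, CH2Cl2, −20 °C
Reagents that add atoms: tert-butyl hydroperoxide CC(C)(C)OO
Why: Sharpless asymmetric epoxidation; the allylic hydroxyl directs oxygen transfer to the 2,3-alkene only, and the D-tartrate should deliver the (2R,3R)-epoxide whose two carbons become C3 and C4.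

Step 2
Reactants: 2 (2R,3R)-2,3-epoxygeraniol
Product: 3 (2S,3R)-2-(iodomethyl)-3-methyl-3-(4-methylpent-3-en-1-yl)oxirane
Conditions: I2, PPh3, imidazole, CH2Cl2, 0 °C
Reagents that add atoms: iodine II
Why: Appel-type iodination of the primary alcohol under neutral conditions should leave the epoxide and both stereocentres untouched (the descriptor at the CH carbon changes only through priorities).

Step 3
Reactants: 3 epoxy iodide; 4 methyl 3-hydroxy-3-methylbutanoate
Product: 6 methyl (5R,6S)-5-(tert-butyldimethylsilyloxy)-2,2,6-trimethyl-6-(4-methylpent-3-en-1-yl)oxane-3-carboxylate (both C3 epimers), via alkylated epoxy hydroxy ester 5 (not isolated)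
Conditions: 4, LiN(iPr)2 (2.2 equiv), THF, −78 to −30 °C; 3, DMPU, −78 to −20 °C; AcOH quench, solvent switch without purification; TBSOTf, 2,6-lutidine, CH2Cl2, −78 to −30 °C
Reagents that add atoms: tert-butyldimethylsilyl trifluoromethanesulfonate CC(C)(C)[Si](C)(C)OS(=O)(=O)C(F)(F)F
Why: Fráter–Seebach-type alkylation followed in the same flask by a silyl-triflate-promoted hydroxy-epoxide cyclisation: LiN(iPr)2 converts 4 into the β-oxido ester enolate, whose carbon displaces iodide from the primary C2 of 3 by SN2 (C1–C2 bond) to give 5. After neutralisation TBSOTf silylates the epoxide oxygen and the tertiary C15 hydroxyl attacks the fully substituted C4 from the rear, the silyl group staying on the C3 oxygen (O–C4 bond). The oxane closes in the 6-endo-tet mode by a borderline SN2 opening. C3 keeps the configuration installed in step 1 and C4 is set by inversion, so both derive from the (2R,3R)-epoxide; C1 forms as a mixture that is erased in step 8. The step needs C- over O-alkylation of the dianion (normal for a lithium enolate and a primary iodide) and 6-endo over 5-exo attack; the latter is favoured by the cation-stabilising fully substituted C4, by non-protic strongly Lewis acidic activation and by the ester, which inductively disfavours charge build-up at C3.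

Step 4
Reactants: 6 oxane ester
Product: 8 methyl (5R,6S)-5-(tert-butyldimethylsilyloxy)-6-(3,3-dimethoxypropyl)-2,2,6-trimethyloxane-3-carboxylate, via C7 aldehyde 7 (not isolated)
Conditions: O3, CH2Cl2, −78 °C; Me2S; then HC(OMe)3, p-TsOH (cat.), rt
Reagents that add atoms: trimethyl orthoformate COC(OC)OC
Why: Ozonolysis cleaves the only alkene to the C7 aldehyde, which is masked in the same flask as its dimethyl acetal (acid-catalysed acetalisation) so that it survives the basic and radical steps.

Step 5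
Reactants: 8 acetal ester
Product: 9 (5R,6S)-5-(tert-butyldimethylsilyloxy)-6-(3,3-dimethoxypropyl)-2,2,6-trimethyloxane-3-carboxylic acid (both C3 epimers)
Conditions: LiOH, THF/MeOH/H2O, 50 °C; then 1 M HCl to pH 4, 0 °C
Reagents that add atoms: lithium hydroxide [Li+].[OH-]
Why: Saponification of the hindered methyl ester; silyl ether and acetal are base-stable and the C1 configuration is irrelevant because C1 becomes a radical in step 8.

Step 6
Reactants: 10 but-3-yn-1-ol; 11 but-3-en-2-one
Product: 13 (5E)-9-hydroxy-6-methylnon-5-en-2-one, via alkenylalane 12 (not isolated)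
Conditions: Me3Al (3 equiv), Cp2ZrCl2 (cat.), CH2Cl2, 0 °C to rt; then 11, CuBr·SMe2 (cat.), THF, 0 °C; aq. HCl
Reagents that add atoms: trimethylaluminium C[Al](C)C
Why: Negishi zirconium-catalysed carboalumination adds methyl and aluminium syn across the terminal alkyne, and copper-catalysed conjugate addition of the resulting (E)-alkenylalane to the enone should fix the (E)-C11=C12 geometry with retention.

Step 7
Reactants: 13 hydroxy enone
Product: 14 (5E)-9-iodo-6-methylnon-5-en-2-one
Conditions: I2, PPh3, imidazole, CH2Cl2, 0 °C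
Reagents that add atoms: iodine II
Why: Appel-type iodination of the primary homoallylic alcohol; ketone and alkene are inert.

Step 8
Reactants: 9 oxane acid; 14 iodo ketone
Product: 17 (5E)-9-[(3R,5R,6S)-5-(tert-butyldimethylsilyloxy)-6-(3,3-dimethoxypropyl)-2,2,6-trimethyloxan-3-yl]-6-methylnon-5-en-2-one, via redox-active ester 15 (not isolated), via alkylzinc iodide 16 (not isolated)
Conditions: 9, N-hydroxyphthalimide, DIC, DMAP (cat.), CH2Cl2, rt; 14, Zn, LiCl, THF, 40 °C; NiCl2·DME (cat.), 4,4′-di-tert-butyl-2,2′-bipyridine, THF/DMF, rt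
Reagents that add atoms: none
Why: Nickel-catalysed decarboxylative alkyl–alkyl Negishi coupling of a redox-active ester: single-electron reduction releases CO2 and the secondary C1 radical, which should be captured by the alkylnickel on the ring face opposite the 1,3-related C3 silyloxy group, so that C14 enters trans to the C3 oxygen (1R).

Step 9
Reactants: 17 methyl ketone
Product: 18 (5E)-9-[(3R,5R,6S)-5-(tert-butyldimethylsilyloxy)-6-(3,3-dimethoxypropyl)-2,2,6-trimethyloxan-3-yl]-6-methylnona-1,5-dien-2-yl trifluoromethanesulfonate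
Conditions: LiN(iPr)2, THF, −78 °C; N-(5-chloropyridin-2-yl)triflimide, −78 °C
Reagents that add atoms: N-(5-chloropyridin-2-yl)bis(trifluoromethanesulfonyl)imide FC(F)(F)S(=O)(=O)N(c1ccc(Cl)cn1)S(=O)(=O)C(F)(F)F
Why: Kinetic deprotonation of the methyl ketone at its methyl group and O-triflation of the enolate should give the 1,1-disubstituted alkenyl triflate that carries C8 and C19.

Step 10
Reactants: 18 alkenyl triflate acetal
Product: 19 (5E)-9-[(3R,5R,6S)-5-(tert-butyldimethylsilyloxy)-2,2,6-trimethyl-6-(3-oxopropyl)oxan-3-yl]-6-methylnona-1,5-dien-2-yl trifluoromethanesulfonate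
Conditions: PPTS (cat.), acetone/H2O, 40 °C
Reagents that add atoms: water O
Why: Mild acid-catalysed acetal hydrolysis unmasks the C7 aldehyde without touching the alkenyl triflate or the hindered silyl ether.

Step 11
Reactants: 19 aldehyde alkenyl triflate
Product: 20 (1R,3R,4S,11E)-3-(tert-butyldimethylsilyloxy)-4,15-epoxycembra-8(19),11-dien-7-ol (both C7 epimers)
Conditions: CrCl2 (excess), NiCl2 (cat.), DMSO/THF, rt, high dilution
Reagents that add atoms: none
Why: Nozaki–Hiyama–Kishi reaction: zerovalent nickel inserts into the alkenyl triflate, transmetalation to chromium and addition to the aldehyde at high dilution close the 14-membered ring and install the exocyclic methylene carbinol; C7 is not controlled here and is corrected in steps 12 and 15.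

Step 12
Reactants: 20 macrocyclic allylic alcohol
Product: 21 (1R,3R,4S,11E)-3-(tert-butyldimethylsilyloxy)-4,15-epoxycembra-8(19),11-dien-7-one
Conditions: Dess–Martin periodinane, CH2Cl2, rt
Reagents that add atoms: none
Why: Dess–Martin oxidation converges both C7 epimers to the α-methylene ketone under neutral conditions.

Step 13
Reactants: 21 silyloxy enone
Product: 22 (1R,3R,4S,11E)-3-hydroxy-4,15-epoxycembra-8(19),11-dien-7-one
Conditions: HF·pyridine, pyridine/THF, 0 °C to rt
Reagents that add atoms: none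
Why: Fluoride-mediated desilylation under buffered conditions that spare the enone and the tertiary ether.

Step 14
Reactants: 22 hydroxy enone
Product: 23 (1R,3R,4S,11E)-7-oxo-4,15-epoxycembra-8(19),11-dien-3-yl acetate
Conditions: Ac2O, pyridine, DMAP (cat.), CH2Cl2, rt
Reagents that add atoms: acetic anhydride CC(=O)OC(C)=O
Why: DMAP-catalysed acylation of the hindered secondary alcohol; no stereocentre is touched.

Step 15
Reactants: 23 acetoxy enone
Product: 24 (1R,3R,4S,7R,11E)-7-hydroxy-4,15-epoxycembra-8(19),11-dien-3-yl acetate (target)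
Conditions: (S)-2-methyl-CBS-oxazaborolidine (cat.), catecholborane, toluene, −78 °C; MeOH, pH 7 buffer
Reagents that add atoms: none
Why: Corey–Bakshi–Shibata reduction: with the (S)-oxazaborolidine the α-branched alkenyl group should act as the large substituent, giving the (7R)-allylic alcohol, while catecholborane avoids hydroboration and spares the acetate.

**Compound list**

1 | geraniol, (2E)-3,7-dimethylocta-2,6-dien-1-ol | CC(C)=CCC/C(C)=C/CO | starting material
2 | [(2R,3R)-3-methyl-3-(4-methylpent-3-en-1-yl)oxiran-2-yl]methanol | OC[C@H]1O[C@]1(C)CCC=C(C)C | intermediate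
3 | (2S,3R)-2-(iodomethyl)-3-methyl-3-(4-methylpent-3-en-1-yl)oxirane | IC[C@H]1O[C@]1(C)CCC=C(C)C | intermediate
4 | methyl 3-hydroxy-3-methylbutanoate | COC(=O)CC(C)(C)O | starting material
5 | methyl 3-hydroxy-3-methyl-2-{[(2R,3R)-3-methyl-3-(4-methylpent-3-en-1-yl)oxiran-2-yl]methyl}butanoate (both C2 epimers) | COC(=O)C(C[C@H]1O[C@]1(C)CCC=C(C)C)C(C)(C)O | intermediate
6 | methyl (5R,6S)-5-(tert-butyldimethylsilyloxy)-2,2,6-trimethyl-6-(4-methylpent-3-en-1-yl)oxane-3-carboxylate (both C3 epimers) | COC(=O)C1C[C@@H](O[Si](C)(C)C(C)(C)C)[C@](C)(CCC=C(C)C)OC1(C)C | intermediate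
7 | methyl (5R,6S)-5-(tert-butyldimethylsilyloxy)-2,2,6-trimethyl-6-(3-oxopropyl)oxane-3-carboxylate | COC(=O)C1C[C@@H](O[Si](C)(C)C(C)(C)C)[C@](C)(CCC=O)OC1(C)C | intermediate
8 | methyl (5R,6S)-5-(tert-butyldimethylsilyloxy)-6-(3,3-dimethoxypropyl)-2,2,6-trimethyloxane-3-carboxylate | COC(=O)C1C[C@@H](O[Si](C)(C)C(C)(C)C)[C@](C)(CCC(OC)OC)OC1(C)C | intermediate
9 | (5R,6S)-5-(tert-butyldimethylsilyloxy)-6-(3,3-dimethoxypropyl)-2,2,6-trimethyloxane-3-carboxylic acid | OC(=O)C1C[C@@H](O[Si](C)(C)C(C)(C)C)[C@](C)(CCC(OC)OC)OC1(C)C | intermediate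
10 | but-3-yn-1-ol | C#CCCO | starting material
11 | but-3-en-2-one | C=CC(C)=O | starting material
12 | dimethyl[(1E)-4-(dimethylalumanyloxy)-2-methylbut-1-en-1-yl]alumane | C[Al](C)/C=C(\C)CCO[Al](C)C | intermediate
13 | (5E)-9-hydroxy-6-methylnon-5-en-2-one | CC(=O)CC/C=C(\C)CCO | intermediate
14 | (5E)-9-iodo-6-methylnon-5-en-2-one | CC(=O)CC/C=C(\C)CCI | intermediate
15 | 1,3-dioxoisoindolin-2-yl ester of acid 9 | O=C(ON1C(=O)c2ccccc2C1=O)C1C[C@@H](O[Si](C)(C)C(C)(C)C)[C@](C)(CCC(OC)OC)OC1(C)C | intermediate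
16 | [(3E)-3-methyl-7-oxooct-3-en-1-yl]zinc iodide | CC(=O)CC/C=C(\C)CC[Zn]I | intermediate
17 | (5E)-9-[(3R,5R,6S)-5-(tert-butyldimethylsilyloxy)-6-(3,3-dimethoxypropyl)-2,2,6-trimethyloxan-3-yl]-6-methylnon-5-en-2-one | CC(=O)CC/C=C(\C)CC[C@@H]1C[C@@H](O[Si](C)(C)C(C)(C)C)[C@](C)(CCC(OC)OC)OC1(C)C | intermediate
18 | enol triflate of 17 at C8/C19 (nona-1,5-dien-2-yl trifluoromethanesulfonate) | C=C(OS(=O)(=O)C(F)(F)F)CC/C=C(\C)CC[C@@H]1C[C@@H](O[Si](C)(C)C(C)(C)C)[C@](C)(CCC(OC)OC)OC1(C)C | intermediate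
19 | C7 aldehyde of 18 (3-oxopropyl side chain on the oxane) | C=C(OS(=O)(=O)C(F)(F)F)CC/C=C(\C)CC[C@@H]1C[C@@H](O[Si](C)(C)C(C)(C)C)[C@](C)(CCC=O)OC1(C)C | intermediate
20 | (1R,3R,4S,11E)-3-(tert-butyldimethylsilyloxy)-4,15-epoxycembra-8(19),11-dien-7-ol (both C7 epimers) | C=C1CC/C=C(\C)CC[C@@H]2C[C@@H](O[Si](C)(C)C(C)(C)C)[C@](C)(CCC1O)OC2(C)C | intermediate
21 | (1R,3R,4S,11E)-3-(tert-butyldimethylsilyloxy)-4,15-epoxycembra-8(19),11-dien-7-one | C=C1CC/C=C(\C)CC[C@@H]2C[C@@H](O[Si](C)(C)C(C)(C)C)[C@](C)(CCC1=O)OC2(C)C | intermediate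
22 | (1R,3R,4S,11E)-3-hydroxy-4,15-epoxycembra-8(19),11-dien-7-one | C=C1CC/C=C(\C)CC[C@@H]2C[C@@H](O)[C@](C)(CCC1=O)OC2(C)C | intermediate
23 | (1R,3R,4S,11E)-7-oxo-4,15-epoxycembra-8(19),11-dien-3-yl acetate | C=C1CC/C=C(\C)CC[C@@H]2C[C@@H](OC(C)=O)[C@](C)(CCC1=O)OC2(C)C | intermediate
24 | (1R,3R,4S,7R,11E)-7-hydroxy-4,15-epoxycembra-8(19),11-dien-3-yl acetate | C=C1CC/C=C(\C)CC[C@@H]2C[C@@H](OC(C)=O)[C@](C)(CC[C@H]1O)OC2(C)C | target

**Step count.** Total: 15 steps. Longest linear sequence: 13 steps (1–5 and 8–15, from geraniol); steps 6 and 7 form a two-step branch that joins at step 8.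

**Steps most likely to fail**

Step 3. The ether may close through the 5-exo mode at C3 (or the ester carbonyl may take part) instead of 6-endo attack at C4. The fallback sets out from 5 and returns at 6. Compound 5 is isolated and allowed to cyclise in the intrinsically favoured 5-exo sense (camphorsulfonic acid, CH2Cl2) to methyl (5S)-5-[(2R)-2-hydroxy-6-methylhept-5-en-2-yl]-2,2-dimethyloxolane-3-carboxylate F1. Rearrangement–ring expansion of this tetrahydrofuranyl carbinol (Zn(OTf)2, wet nitromethane) then follows: the ring oxygen displaces the activated tertiary hydroxyl at C4 to a bridged oxonium ion, which water reopens at C3. Double inversion at C3 and single inversion at C4 should give methyl (5R,6S)-5-hydroxy-2,2,6-trimethyl-6-(4-methylpent-3-en-1-yl)oxane-3-carboxylate F2. Silylation (TBSOTf, 2,6-lutidine) gives 6.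

Step 8. Capture of the C1 radical by nickel may show poor facial selectivity, or the alkylnickel may undergo β-alkoxide elimination. The fallback sets out from 9 and returns at 17. The redox-active ester 15 is reduced under photoredox conditions (Ru(bpy)3(PF6)2, Hantzsch ester, blue light) in the presence of 11, so that the C1 radical adds directly to the enone trans to the C3 silyloxy group (Giese reaction). This gives 4-[(3R,5R,6S)-5-(tert-butyldimethylsilyloxy)-6-(3,3-dimethoxypropyl)-2,2,6-trimethyloxan-3-yl]butan-2-one F3. The methyl ketone is converted through its enol phosphate (LiN(iPr)2, ClP(O)(OEt)2, then LiN(iPr)2) into (3R,5R,6S)-3-(but-3-yn-1-yl)-5-(tert-butyldimethylsilyloxy)-6-(3,3-dimethoxypropyl)-2,2,6-trimethyloxane F4. Zirconium-catalysed carboalumination and copper-catalysed conjugate addition of the alkenylalane to 11, as in step 6, give 17.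

Step 11. Oligomerisation or reduction of the alkenyl triflate may compete with ring closure. The fallback sets out from 18 and returns at 20; it uses a nickel-catalysed reductive alkyne–aldehyde macrocyclisation. Elimination of 18 (LiN(iPr)2, THF, −78 °C) gives the terminal alkyne (3R,5R,6S)-5-(tert-butyldimethylsilyloxy)-6-(3,3-dimethoxypropyl)-2,2,6-trimethyl-3-[(3E)-3-methyloct-3-en-7-yn-1-yl]oxane F5. Acetal hydrolysis as in step 10 gives 3-{(2S,3R,5R)-3-(tert-butyldimethylsilyloxy)-2,6,6-trimethyl-5-[(3E)-3-methyloct-3-en-7-yn-1-yl]oxan-2-yl}propanal F6. Ni(cod)2 with a bulky N-heterocyclic carbene ligand and Et3SiH should close the ring in the exocyclic-methylene mode to (1R,3R,4S,11E)-3-(tert-butyldimethylsilyloxy)-7-(triethylsilyloxy)-4,15-epoxycembra-8(19),11-diene F7. Selective removal of the triethylsilyl group (AcOH, THF/H2O) gives 20.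

**Further compounds**

F1 | step 3 | methyl (5S)-5-[(2R)-2-hydroxy-6-methylhept-5-en-2-yl]-2,2-dimethyloxolane-3-carboxylate | COC(=O)C1C[C@@H]([C@](C)(O)CCC=C(C)C)OC1(C)C
F2 | step 3 | methyl (5R,6S)-5-hydroxy-2,2,6-trimethyl-6-(4-methylpent-3-en-1-yl)oxane-3-carboxylate | COC(=O)C1C[C@@H](O)[C@](C)(CCC=C(C)C)OC1(C)C
F3 | step 8 | 4-[(3R,5R,6S)-5-(tert-butyldimethylsilyloxy)-6-(3,3-dimethoxypropyl)-2,2,6-trimethyloxan-3-yl]butan-2-one | CC(=O)CC[C@@H]1C[C@@H](O[Si](C)(C)C(C)(C)C)[C@](C)(CCC(OC)OC)OC1(C)C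
F4 | step 8 | (3R,5R,6S)-3-(but-3-yn-1-yl)-5-(tert-butyldimethylsilyloxy)-6-(3,3-dimethoxypropyl)-2,2,6-trimethyloxane | C#CCC[C@@H]1C[C@@H](O[Si](C)(C)C(C)(C)C)[C@](C)(CCC(OC)OC)OC1(C)C
F5 | step 11 | (3R,5R,6S)-5-(tert-butyldimethylsilyloxy)-6-(3,3-dimethoxypropyl)-2,2,6-trimethyl-3-[(3E)-3-methyloct-3-en-7-yn-1-yl]oxane | C#CCC/C=C(\C)CC[C@@H]1C[C@@H](O[Si](C)(C)C(C)(C)C)[C@](C)(CCC(OC)OC)OC1(C)C
F6 | step 11 | 3-{(2S,3R,5R)-3-(tert-butyldimethylsilyloxy)-2,6,6-trimethyl-5-[(3E)-3-methyloct-3-en-7-yn-1-yl]oxan-2-yl}propanal | C#CCC/C=C(\C)CC[C@@H]1C[C@@H](O[Si](C)(C)C(C)(C)C)[C@](C)(CCC=O)OC1(C)C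
F7 | step 11 | (1R,3R,4S,11E)-3-(tert-butyldimethylsilyloxy)-7-(triethylsilyloxy)-4,15-epoxycembra-8(19),11-diene | C=C1CC/C=C(\C)CC[C@@H]2C[C@@H](O[Si](C)(C)C(C)(C)C)[C@](C)(CCC1O[Si](CC)(CC)CC)OC2(C)C
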